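Readings and results stem from a simulated flask from invented constants; noise was put on by code.

Target is lost at 0.0444 s⁻¹ in the beta run and at 0.00418 s⁻¹ in the delta run, about ten times as fast in the hotter run.

all flasks: starting material 0.0020 M

| run | partner | second substrate | third substrate | temperature | remark | time |
|---|---|---|---|---|---|---|
| delta | 4 mM | 0.50 mM | 2 mM | 36 °C | run made earlier |  |
| beta | 4 mM | 0.75 mM | 2 mM | 61 °C | run made earlier |  |
| grey | 4.00 mM | 1.00 mM | 2.00 mM | 40 °C |  | 2.0 min |
| ochre | 4.00 mM | 1.00 mM | 2.00 mM | 55 °C |  | 2.0 min |
| amber | 4.00 mM | 1.00 mM | 2.00 mM | 70 °C |  | 2.0 min |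
| violet | 4.00 mM | 1.00 mM | 2.00 mM | 25 °C |  | 2.0 min |

| run | time / s | target / % | over-reaction product / % | starting material / % |
|---|---|---|---|---|
| delta | 15.0 | 77.9 | 4.8 | 17.5 |
| delta | 30.0 | 78.5 | 9.6 | 11.5 |
| delta | 50.0 | 75.1 | 14.4 | 9.8 |
| delta | 60.0 | 71.4 | 19.3 | 11.2 |
| delta | 80.0 | 65.7 | 26.5 | 7.8 |
| delta | 90.0 | 64.2 | 29.3 | 8.2 |
| beta | 10.0 | 54.3 | 27.0 | 16.4 |
| beta | 20.0 | 36.4 | 48.5 | 18.9 |
| beta | 30.0 | 22.3 | 62.1 | 17.1 |

(readings scatter by 1 percentage point)



1. the flask that comes out highest in share of target in all that became target or over-reaction product, or "all alike" when all lie within 1.5 percentage points (grey / ochre / amber / violet / all alike)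
2. share of target in all that became target or over-reaction product, grey
3. share of target in all that became target or over-reaction product, ochre
4. share of target in all that became target or over-reaction product, amber
5. share of target in all that became target or over-reaction product, violet

I read those two rates from the share, or selectivity: target as a fraction of target plus over-reaction product. Leftover starting material does not enter it. I take the amount of target as the one concentration that sets the rate, a first-order decay with a time constant. If target appears right at the start, the share then falls as exp(−N), where N is the elapsed time divided by that time constant. I call N the ageing number.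

Delta supports a clock starting near zero: starting material is down to 17.5 % at 15.0 s, and the reading at 30.0 s gives 0.00385 s⁻¹, close to the late rate.

The two runs differ in second substrate as well as temperature, so they cannot separate the two. I commit to temperature as the cause, which gives an activation energy of 81.2 kJ mol⁻¹. For violet the rate is 0.00130 s⁻¹, so N is 0.156 and the share 85.6 %. For grey, N is 0.750 and the share 47.2 %. For ochre, N is 3.12 and the share 4.42 %. For amber, N is 11.5 and the share 0.00106 %. One number is enough if target forms quickly in the cold flasks too, and that is my weak point.

The forecast differs from my reckoning. It names violet and gives 67 % for violet, 24 % for grey, 1 % for ochre and 0.1 % for amber, on the grounds “Assuming first order in second substrate”.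

The flasks give 85.7 % for violet, the highest, then 46.5 % for grey, 4.12 % for ochre and 0 % for amber. The forecast's violet stands lower. Changing second substrate by itself from the delta run to violet's charge leaves the share at 90.0 s at 68.6 %, where it was 68.9 %.

    starting material + partner → target (k = 110 M⁻¹ s⁻¹, Ea = 52.0 kJ mol⁻¹)
    second substrate + partner → second product (k = 130 M⁻¹ s⁻¹, Ea = 47.0 kJ mol⁻¹)
    third substrate + partner → third product (k = 55.0 M⁻¹ s⁻¹, Ea = 46.0 kJ mol⁻¹)
    target → over-reaction product (k = 0.00660 s⁻¹, Ea = 80.0 kJ mol⁻¹)
    partner → decomposed reagent (k = 0.0130 s⁻¹, Ea = 98.0 kJ mol⁻¹)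
    (constants at 40 °C)

Violet left for 20.0 min has N of 1.56, so I expect a share of 21.0 %; the flask gives 18.8 %.

Violet stopped at 50 s has N of 0.0650, so I expect 93.7 %. The computed flask gives 94.3 %.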